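**Plan**

1. Numbering (guaiane): C1/C5 are the ring-fusion carbons, C2–C4 complete the cyclopentane (methyl C15 on C4), C6–C10 complete the cycloheptane (methyl C14 on C10), C11 on C7 carries C12 (lactone C=O) and C13 (CH2OAc); β is the face of the C5–O–C11 bridge.
2. Cuts: the tiglate at O2 and the acetate at O13, then C10–CH3, then the lactone bond O8–C12, then both oxolane bonds C5–O and C7–C11 in one event, giving epoxy enone 13 and diethyl ketomalonate 14. Compound 13 is cut at C9=C10 (metathesis), C4–CH3, C1–vinyl and C5–C6 back to (S)-4-silyloxycyclopentenone 1.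
3. Enabling feature: the oxolane oxygen on C5 is anti to the 4-OH (the mark of a backside-opened 4α,5α-oxirane); C7 is the α-carbon of C8 once C8 is a ketone and lies 1,3 to C5; C11 is a carbinol carbon flanked by two carboxyl-level carbons, i.e. the carbonyl carbon of a ketomalonate.
4. Forward order of rings: cyclopentene (from 1), cycloheptenone (ring-closing metathesis), oxirane, oxolane (key step), γ-lactone. The C9=C10 bond and the second ester are helpers (regiocontrol of enolisation; symmetric, non-enolisable electrophile) and are removed later by methyl addition and by reduction.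
5. Stereochemistry: C2 from 1; C1 by anti cuprate addition; C4 by hydroxyl-directed epoxidation; C5 by inversion and C7 by β-face aldol addition in the key step; C10 by cuprate attack anti to the oxa bridge; C8 by hydride attack anti to C11; C11 by lactonisation of the only ester that can reach O8.

Key step: step 10

Remark on the chemistry: the target is taken exactly as the SMILES gives it; the 2-methylbut-2-enoate is the E isomer (tiglate), and in all bridged compounds H-1, H-7 and H-8 are α and H-10 is β.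

**Route**

Step 1
Reactants: 1 (S)-4-(tert-butyldimethylsilyloxy)cyclopent-2-en-1-one
Product: 2 (S)-4-(tert-butyldimethylsilyloxy)-2-iodocyclopent-2-en-1-one
Conditions: I2, pyridine, CH2Cl2, 0 °C to rt
Reagents that add atoms: iodine, II
Why: α-iodination of the enone (conjugate addition of pyridine, iodination of the enolate, elimination) should give the 2-iodoenone without touching the silyloxy stereocenter.

Step 2
Reactants: 2 (S)-4-(tert-butyldimethylsilyloxy)-2-iodocyclopent-2-en-1-one; 3 (3-ethoxy-3-oxopropyl)zinc bromide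
Product: 4 ethyl 3-[(3S)-3-(tert-butyldimethylsilyloxy)-5-oxocyclopent-1-en-1-yl]propanoate
Conditions: PdCl2(dppf) (5 mol%), THF/DMF, rt
Reagents that add atoms: none
Why: Negishi coupling of the α-iodoenone with the ester-bearing alkylzinc reagent should attach C6–C8, the dppf ligand suppressing β-hydride elimination.

Step 3
Reactants: 4 ethyl 3-[(3S)-3-(tert-butyldimethylsilyloxy)-5-oxocyclopent-1-en-1-yl]propanoate
Product: 6 ethyl 3-[(4S,5S)-4-(tert-butyldimethylsilyloxy)-2-(trifluoromethylsulfonyloxy)-5-vinylcyclopent-1-en-1-yl]propanoate, via bromomagnesium enolate 5 (not isolated)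
Conditions: vinylMgBr, CuBr·SMe2 (20 mol%), THF, −78 °C; then N-(5-chloropyridin-2-yl)bis(trifluoromethanesulfonimide), −78 to 0 °C
Reagents that add atoms: vinylmagnesium bromide, C=C[Mg]Br; N-(5-chloropyridin-2-yl)bis(trifluoromethanesulfonimide), FC(F)(F)S(=O)(=O)N(c1ccc(Cl)cn1)S(=O)(=O)C(F)(F)F
Why: copper-catalysed conjugate addition of the vinyl Grignard reagent anti to the silyloxy group should set C1 (trans to O2), and O-triflation of the regiodefined enolate should lock the double bond at C4=C5 before it can equilibrate or expel the silyloxy group.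

Step 4
Reactants: 6 ethyl 3-[(4S,5S)-4-(tert-butyldimethylsilyloxy)-2-(trifluoromethylsulfonyloxy)-5-vinylcyclopent-1-en-1-yl]propanoate
Product: 7 ethyl 3-[(4S,5S)-4-(tert-butyldimethylsilyloxy)-2-methyl-5-vinylcyclopent-1-en-1-yl]propanoate
Conditions: MeZnCl, Pd(PPh3)4 (5 mol%), THF, 50 °C
Reagents that add atoms: methylzinc chloride, C[Zn]Cl
Why: Negishi coupling of the enol triflate with methylzinc chloride should install the C4 methyl group on the tetrasubstituted C4=C5 bond while the ester is tolerated.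

Step 5
Reactants: 7 ethyl 3-[(4S,5S)-4-(tert-butyldimethylsilyloxy)-2-methyl-5-vinylcyclopent-1-en-1-yl]propanoate
Product: 9 5-[(4S,5S)-4-(tert-butyldimethylsilyloxy)-2-methyl-5-vinylcyclopent-1-en-1-yl]pent-1-en-3-one, via Weinreb amide 8 (not isolated)
Conditions: MeNHOMe·HCl, iPrMgCl, THF, −20 °C; then vinylMgBr, 0 °C; inverse quench into cold 1 M HCl
Reagents that add atoms: vinylmagnesium bromide, C=C[Mg]Br; N,O-dimethylhydroxylamine hydrochloride, CNOC.Cl (its atoms stay only in 8)
Why: in-situ Weinreb amide formation followed by vinyl Grignard addition should stop at the ketone through the chelated tetrahedral intermediate, the acidic inverse quench preventing conjugate addition of the freed amine to the vinyl ketone.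

Step 6
Reactants: 9 5-[(4S,5S)-4-(tert-butyldimethylsilyloxy)-2-methyl-5-vinylcyclopent-1-en-1-yl]pent-1-en-3-one
Product: 10 2α-(tert-butyldimethylsilyloxy)-4-methyl-1αH-bicyclo[5.3.0]deca-4,9-dien-8-one (guaiane numbering)
Conditions: second-generation Grubbs catalyst (5 mol%), CH2Cl2 (0.005 M), 40 °C
Reagents that add atoms: none
Why: ring-closing metathesis between the C1 vinyl group and the vinyl ketone should close the seven-membered ring as the C9=C10 enone, the tetrasubstituted C4=C5 bond being inert.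

Step 7
Reactants: 10 2α-(tert-butyldimethylsilyloxy)-4-methyl-1αH-bicyclo[5.3.0]deca-4,9-dien-8-one
Product: 11 2α-hydroxy-4-methyl-1αH-bicyclo[5.3.0]deca-4,9-dien-8-one
Conditions: HF·pyridine, THF, 0 °C to rt
Reagents that add atoms: none
Why: fluoride-mediated desilylation should free the homoallylic C2 hydroxyl that is needed as the directing group in the next step.

Step 8
Reactants: 11 2α-hydroxy-4-methyl-1αH-bicyclo[5.3.0]deca-4,9-dien-8-one
Product: 12 4α,5α-epoxy-2α-hydroxy-4β-methyl-1αH-bicyclo[5.3.0]dec-9-en-8-one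
Conditions: VO(acac)2 (5 mol%), tBuOOH, CH2Cl2, 0 °C to rt
Reagents that add atoms: tert-butyl hydroperoxide, CC(C)(C)OO
Why: hydroxyl-directed epoxidation should deliver oxygen from the vanadate ester of the cyclopent-3-enol to the α face of the electron-rich C4=C5 bond (syn to OH), setting C4 and the α-oxirane and leaving the electron-poor enone untouched.

Step 9
Reactants: 12 4α,5α-epoxy-2α-hydroxy-4β-methyl-1αH-bicyclo[5.3.0]dec-9-en-8-one
Product: 13 2α-(tert-butyldimethylsilyloxy)-4α,5α-epoxy-4β-methyl-1αH-bicyclo[5.3.0]dec-9-en-8-one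
Conditions: TBSCl, imidazole, DMF, rt
Reagents that add atoms: tert-butyldimethylsilyl chloride, CC(C)(C)[Si](C)(C)Cl
Why: silylation under neutral imidazole conditions should protect the secondary alcohol for the later acylation sequence without opening the acid-sensitive oxirane.

Step 10
Reactants: 13 2α-(tert-butyldimethylsilyloxy)-4α,5α-epoxy-4β-methyl-1αH-bicyclo[5.3.0]dec-9-en-8-one; 14 diethyl 2-oxopropanedioate (diethyl ketomalonate)
Product: 17 diethyl 2α-(tert-butyldimethylsilyloxy)-5β,11-epoxy-4α-hydroxy-8-oxo-14-norguai-9-ene-12,13-dioate, via lithium dienolate 15 (not isolated), via epoxy aldol 16 (not isolated)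
Conditions: LDA, THF, −78 °C; then 14, −78 °C; then camphorsulfonic acid, CH2Cl2, −78 to 0 °C
Reagents that add atoms: none
Why: kinetic α′-deprotonation of the cross-conjugated enone gives lithium dienolate 15, which adds to the non-enolisable, highly electrophilic ketone of 14 (aldol addition, C7–C11); protonation then lets the new tertiary C11–OH open the activated 4α,5α-oxirane at C5 (C5–O), so that the two events amount to a formal [3+2] union of a C=O group with the C5–C6–C7 unit. The closest known reaction types are the lithium enolate aldol addition to ketomalonates and the acid-catalysed epoxy-alcohol cyclisation used for oxolanes in polyether synthesis. The only ring closed is the oxolane O–C11–C7–C6–C5, by a 5-exo-tet opening at C5, the 6-endo mode at C4 being out of reach of the β-side chain. C5 is set by stereospecific backside attack (inversion, giving 5β-O and leaving the 4α-OH with retention), C7 by enolate attack on the β face, anti to the pseudo-axial oxirane oxygen that sits 1,3 to C7 on the α face, and C11 is not yet stereogenic because its two ester groups are identical. The step needs regioselective enolisation (secured by the C9=C10 bond, which leaves only C7–H acidic), β-facial selectivity at C7 (secured by the α-oxirane, and only the 7β adduct can reach the rear of C5) and attack at C5 instead of C4 (secured by the five-membered transition state).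

Step 11
Reactants: 17 diethyl 2α-(tert-butyldimethylsilyloxy)-5β,11-epoxy-4α-hydroxy-8-oxo-14-norguai-9-ene-12,13-dioate
Product: 19 diethyl 2α-(tert-butyldimethylsilyloxy)-5β,11-epoxy-4α-hydroxy-8-oxoguaiane-12,13-dioate (10α-methyl), via lithium enolate 18 (not isolated)
Conditions: Me2CuLi (from MeLi and CuBr·SMe2, excess), Et2O, −78 to −30 °C; aq NH4Cl
Reagents that add atoms: lithium dimethylcuprate, [Li+].C[Cu-]C
Why: conjugate addition of the Gilman cuprate to the cycloheptenone should deliver the methyl group to C10 from the α face, anti to the C5–O–C11 bridge and its ester groups that cover the β face, so that H-10 ends β.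

Step 12
Reactants: 19 diethyl 2α-(tert-butyldimethylsilyloxy)-5β,11-epoxy-4α-hydroxy-8-oxoguaiane-12,13-dioate
Product: 21 ethyl 2α-(tert-butyldimethylsilyloxy)-5β,11-epoxy-4α-hydroxy-12-oxo-8β,12-epoxyguaian-13-oate (the 12,8β-lactone ester), via hydroxy diester 20 (not isolated)
Conditions: NaBH4, EtOH, −20 °C to rt
Reagents that add atoms: none
Why: borohydride should attack the C8 ketone from the α face, anti to the fully substituted C11 on C7, and the 8β-alkoxide can reach only the ester syn to it, so that lactonisation (intramolecular transesterification) fixes the configuration of C11.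

Step 13
Reactants: 21 the 12,8β-lactone ethyl ester
Product: 23 2α-(tert-butyldimethylsilyloxy)-5β,11-epoxy-4α-hydroxy-12,8β-olidoguaian-13-oic acid, via dilithium hydroxy dicarboxylate 22 (not isolated)
Conditions: LiOH·H2O, THF/H2O, rt; then 1 M HCl to pH 2, 0 °C to rt
Reagents that add atoms: lithium hydroxide, [Li+].[OH-]
Why: saponification should hydrolyse the ethyl ester (the lactone opens reversibly), and on acidification only the cis γ-lactone to O8 can re-form, so C8 and C11 are unchanged and the second carboxyl is left free.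

Step 14
Reactants: 23 2α-(tert-butyldimethylsilyloxy)-5β,11-epoxy-4α-hydroxy-12,8β-olidoguaian-13-oic acid
Product: 24 2α-(tert-butyldimethylsilyloxy)-5β,11-epoxy-4α,13-dihydroxyguaian-12,8β-olide
Conditions: BH3·SMe2, THF, 0 °C to rt; MeOH quench
Reagents that add atoms: none
Why: borane reduces a carboxylic acid (through the acyloxyborane) much faster than a lactone, so the acid should be taken to the C13 primary alcohol chemoselectively.

Step 15
Reactants: 24 2α-(tert-butyldimethylsilyloxy)-5β,11-epoxy-4α,13-dihydroxyguaian-12,8β-olide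
Product: 25 13-acetoxy-2α-(tert-butyldimethylsilyloxy)-5β,11-epoxy-4α-hydroxyguaian-12,8β-olide
Conditions: Ac2O, pyridine, DMAP (cat.), CH2Cl2, 0 °C
Reagents that add atoms: acetic anhydride, CC(=O)OC(C)=O
Why: DMAP-catalysed acetylation should take the only unhindered free hydroxyl (primary C13–OH), the tertiary C4–OH being inert at 0 °C.

Step 16
Reactants: 25 13-acetoxy-2α-(tert-butyldimethylsilyloxy)-5β,11-epoxy-4α-hydroxyguaian-12,8β-olide
Product: 26 13-acetoxy-5β,11-epoxy-2α,4α-dihydroxyguaian-12,8β-olide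
Conditions: HF·pyridine, THF, 0 °C to rt
Reagents that add atoms: none
Why: fluoride-mediated desilylation should free the C2 hydroxyl under acidic conditions that leave the acetate and the lactone intact.

Step 17
Reactants: 26 13-acetoxy-5β,11-epoxy-2α,4α-dihydroxyguaian-12,8β-olide
Product: 27 CNP0112086.1 (13-acetoxy-5β,11-epoxy-4α-hydroxy-2α-tigloyloxyguaian-12,8β-olide)
Conditions: (E)-2-methylbut-2-enoyl chloride, Et3N, DMAP, CH2Cl2, 0 °C to rt
Reagents that add atoms: tigloyl chloride, C/C=C(\C)C(=O)Cl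
Why: DMAP-catalysed acylation should esterify the secondary C2–OH only (the tertiary C4–OH does not react), and the E geometry of the tiglate is the stable one.

**Compound list**

1 | (S)-4-(tert-butyldimethylsilyloxy)cyclopent-2-en-1-one | CC(C)(C)[Si](C)(C)O[C@H]1CC(=O)C=C1 | starting material
2 | (S)-4-(tert-butyldimethylsilyloxy)-2-iodocyclopent-2-en-1-one | CC(C)(C)[Si](C)(C)O[C@H]1CC(=O)C(I)=C1 | intermediate
3 | (3-ethoxy-3-oxopropyl)zinc bromide | CCOC(=O)CC[Zn]Br | starting material
4 | ethyl 3-[(3S)-3-(tert-butyldimethylsilyloxy)-5-oxocyclopent-1-en-1-yl]propanoate | CC(C)(C)[Si](C)(C)O[C@H]1CC(=O)C(CCC(=O)OCC)=C1 | intermediate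
5 | bromomagnesium enolate of the vinyl 1,4-adduct of 4 (formed in situ) | CC(C)(C)[Si](C)(C)O[C@H]1CC(O[Mg]Br)=C(CCC(=O)OCC)[C@@H]1C=C | intermediate
6 | ethyl 3-[(4S,5S)-4-(tert-butyldimethylsilyloxy)-2-(trifluoromethylsulfonyloxy)-5-vinylcyclopent-1-en-1-yl]propanoate | CC(C)(C)[Si](C)(C)O[C@H]1CC(OS(=O)(=O)C(F)(F)F)=C(CCC(=O)OCC)[C@@H]1C=C | intermediate
7 | ethyl 3-[(4S,5S)-4-(tert-butyldimethylsilyloxy)-2-methyl-5-vinylcyclopent-1-en-1-yl]propanoate | CC(C)(C)[Si](C)(C)O[C@H]1CC(C)=C(CCC(=O)OCC)[C@@H]1C=C | intermediate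
8 | 3-[(4S,5S)-4-(tert-butyldimethylsilyloxy)-2-methyl-5-vinylcyclopent-1-en-1-yl]-N-methoxy-N-methylpropanamide (formed in situ) | CC(C)(C)[Si](C)(C)O[C@H]1CC(C)=C(CCC(=O)N(C)OC)[C@@H]1C=C | intermediate
9 | 5-[(4S,5S)-4-(tert-butyldimethylsilyloxy)-2-methyl-5-vinylcyclopent-1-en-1-yl]pent-1-en-3-one | CC(C)(C)[Si](C)(C)O[C@H]1CC(C)=C(CCC(=O)C=C)[C@@H]1C=C | intermediate
10 | 2α-(tert-butyldimethylsilyloxy)-4-methyl-1αH-bicyclo[5.3.0]deca-4,9-dien-8-one (guaiane numbering) | CC(C)(C)[Si](C)(C)O[C@H]1CC(C)=C2CCC(=O)C=C[C@H]12 | intermediate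
11 | 2α-hydroxy-4-methyl-1αH-bicyclo[5.3.0]deca-4,9-dien-8-one | O[C@H]1CC(C)=C2CCC(=O)C=C[C@H]12 | intermediate
12 | 4α,5α-epoxy-2α-hydroxy-4β-methyl-1αH-bicyclo[5.3.0]dec-9-en-8-one | O[C@H]1C[C@@]2(C)O[C@]23CCC(=O)C=C[C@H]13 | intermediate
13 | 2α-(tert-butyldimethylsilyloxy)-4α,5α-epoxy-4β-methyl-1αH-bicyclo[5.3.0]dec-9-en-8-one | CC(C)(C)[Si](C)(C)O[C@H]1C[C@@]2(C)O[C@]23CCC(=O)C=C[C@H]13 | intermediate
14 | diethyl 2-oxopropanedioate (diethyl ketomalonate) | CCOC(=O)C(=O)C(=O)OCC | starting material
15 | lithium dienolate of 13 (C7=C8–OLi, oxirane intact; formed in situ) | CC(C)(C)[Si](C)(C)O[C@H]1C[C@@]2(C)O[C@]23CC=C(O[Li])C=C[C@H]13 | intermediate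
16 | epoxy aldol: diethyl 2-hydroxy-2-[2α-(tert-butyldimethylsilyloxy)-4α,5α-epoxy-4β-methyl-8-oxo-1αH-bicyclo[5.3.0]dec-9-en-7β-yl]propanedioate (formed in situ) | CC(C)(C)[Si](C)(C)O[C@H]1C[C@@]2(C)O[C@]23C[C@@H](C(=O)C=C[C@H]13)C(O)(C(=O)OCC)C(=O)OCC | intermediate
17 | diethyl 2α-(tert-butyldimethylsilyloxy)-5β,11-epoxy-4α-hydroxy-8-oxo-14-norguai-9-ene-12,13-dioate | CC(C)(C)[Si](C)(C)O[C@H]1C[C@@](C)(O)[C@@]23C[C@@H](C(=O)C=C[C@H]12)C(C(=O)OCC)(C(=O)OCC)O3 | intermediate
18 | lithium C8 enolate (C8=C9) of the methyl adduct, C4 alkoxide also lithiated (formed in situ) | CC(C)(C)[Si](C)(C)O[C@H]1C[C@@](C)(O[Li])[C@@]23C[C@@H](C(O[Li])=C[C@@H](C)[C@H]12)C(C(=O)OCC)(C(=O)OCC)O3 | intermediate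
19 | diethyl 2α-(tert-butyldimethylsilyloxy)-5β,11-epoxy-4α-hydroxy-8-oxoguaiane-12,13-dioate (10α-methyl) | CC(C)(C)[Si](C)(C)O[C@H]1C[C@@](C)(O)[C@@]23C[C@@H](C(=O)C[C@@H](C)[C@H]12)C(C(=O)OCC)(C(=O)OCC)O3 | intermediate
20 | diethyl 2α-(tert-butyldimethylsilyloxy)-5β,11-epoxy-4α,8β-dihydroxyguaiane-12,13-dioate (formed in situ) | CC(C)(C)[Si](C)(C)O[C@H]1C[C@@](C)(O)[C@@]23C[C@@H]([C@H](O)C[C@@H](C)[C@H]12)C(C(=O)OCC)(C(=O)OCC)O3 | intermediate
21 | ethyl 2α-(tert-butyldimethylsilyloxy)-5β,11-epoxy-4α-hydroxy-12,8β-olidoguaian-13-oate | CC(C)(C)[Si](C)(C)O[C@H]1C[C@@](C)(O)[C@@]23C[C@H]4[C@@H](C[C@@H](C)[C@H]12)OC(=O)[C@@]4(C(=O)OCC)O3 | intermediate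
22 | dilithium 2α-(tert-butyldimethylsilyloxy)-5β,11-epoxy-4α,8β-dihydroxyguaiane-12,13-dioate (formed in situ) | CC(C)(C)[Si](C)(C)O[C@H]1C[C@@](C)(O)[C@@]23C[C@@H]([C@H](O)C[C@@H](C)[C@H]12)C(C(=O)O[Li])(C(=O)O[Li])O3 | intermediate
23 | 2α-(tert-butyldimethylsilyloxy)-5β,11-epoxy-4α-hydroxy-12,8β-olidoguaian-13-oic acid | CC(C)(C)[Si](C)(C)O[C@H]1C[C@@](C)(O)[C@@]23C[C@H]4[C@@H](C[C@@H](C)[C@H]12)OC(=O)[C@@]4(C(=O)O)O3 | intermediate
24 | 2α-(tert-butyldimethylsilyloxy)-5β,11-epoxy-4α,13-dihydroxyguaian-12,8β-olide | CC(C)(C)[Si](C)(C)O[C@H]1C[C@@](C)(O)[C@@]23C[C@H]4[C@@H](C[C@@H](C)[C@H]12)OC(=O)[C@@]4(CO)O3 | intermediate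
25 | 13-acetoxy-2α-(tert-butyldimethylsilyloxy)-5β,11-epoxy-4α-hydroxyguaian-12,8β-olide | CC(C)(C)[Si](C)(C)O[C@H]1C[C@@](C)(O)[C@@]23C[C@H]4[C@@H](C[C@@H](C)[C@H]12)OC(=O)[C@@]4(COC(C)=O)O3 | intermediate
26 | 13-acetoxy-5β,11-epoxy-2α,4α-dihydroxyguaian-12,8β-olide | O[C@H]1C[C@@](C)(O)[C@@]23C[C@H]4[C@@H](C[C@@H](C)[C@H]12)OC(=O)[C@@]4(COC(C)=O)O3 | intermediate
27 | CNP0112086.1: 13-acetoxy-5β,11-epoxy-4α-hydroxy-2α-[(E)-2-methylbut-2-enoyloxy]guaian-12,8β-olide | C/C=C(\C)C(=O)O[C@H]1C[C@@](C)(O)[C@@]23C[C@H]4[C@@H](C[C@@H](C)[C@H]12)OC(=O)[C@@]4(COC(C)=O)O3 | target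

**Step count**

Total: 17 steps. Longest linear sequence: 17 steps (1 to 27).

**Steps most likely to fail**

Step 10. What may go wrong: the aldol addition may take place on the α face of C7, giving an adduct that cannot reach C5, or the acid may trigger a 1,2-shift of the tetrasubstituted oxirane before the hydroxyl engages. The fallback sets out from 13 and comes back at 17, and replaces the one-flask kinetic cascade by a decoupled sequence with thermodynamic correction at C7. LDA and Me3SiCl should give the cross-conjugated trimethylsilyl dienol ether F1. A Lewis-base-catalysed Mukaiyama aldol addition to 14 (catalytic tetrabutylammonium difluorotriphenylsilicate, THF, −78 °C) should then give the O-silylated epoxy aldol F2 as a mixture at C7, with no acid in contact with the oxirane. Catalytic DBU should interconvert the C7 epimers through the enol. PPTS in MeOH should then unmask the tertiary alcohol and close only the 7β epimer to 17; the 7α epimer is returned to the equilibration.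

Step 11. What may go wrong: the methyl group may be delivered to the β face of C10, or the facial preference may be weak. The fallback sets out from 19 (whichever C10 epimers the cuprate step delivers) and comes back at 21 through 20; C10 is then set by placing H-10 under hydroxyl direction instead of by a sterically controlled C–C bond formation. Dehydrogenation with 2-iodoxybenzoic acid (DMSO, 70 °C) should give the β-methyl enone F3, the bridgehead C7 being unable to take part. Luche reduction (NaBH4, CeCl3·7H2O, MeOH, −78 °C) should give the 8β-allylic alcohol F4, which is kept cold so that it does not lactonise. Hydrogenation with [Ir(cod)(PCy3)(py)]PF6 under H2 in CH2Cl2 should deliver hydrogen to C10 from the β face, syn to the 8β-OH, to give 20, which lactonises to 21 as in step 12.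

Step 12. What may go wrong: hydride may be delivered to the β face of C8, leaving an 8α-alcohol that cannot lactonise. The fallback sets out from 19 and comes back at 23; the lactone C8–O bond is then formed by displacement at C8 instead of by acylation of an 8β-alcohol. The 8α-hydroxy diester F5 from the reduction should be saponified (LiOH, THF/H2O) to the 8α-hydroxy diacid F6. A Mitsunobu lactonisation (PPh3, diisopropyl azodicarboxylate, THF, 0 °C) should then let the carboxyl group syn to C8 displace the activated 8α-oxygen with inversion, giving lactone acid 23 directly.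

**Further compounds**

F1 | step 10 | trimethylsilyl dienol ether of 13 (C7=C8–OSiMe3) | CC(C)(C)[Si](C)(C)O[C@H]1C[C@@]2(C)O[C@]23CC=C(O[Si](C)(C)C)C=C[C@H]13
F2 | step 10 | O-trimethylsilyl epoxy aldol (mixture at C7) | CC(C)(C)[Si](C)(C)O[C@H]1C[C@@]2(C)O[C@]23CC(C(=O)C=C[C@H]13)C(O[Si](C)(C)C)(C(=O)OCC)C(=O)OCC
F3 | step 11 | diethyl 2α-(tert-butyldimethylsilyloxy)-5β,11-epoxy-4α-hydroxy-8-oxoguai-9-ene-12,13-dioate (β-methyl enone) | CC(C)(C)[Si](C)(C)O[C@H]1C[C@@](C)(O)[C@@]23C[C@@H](C(=O)C=C(C)[C@H]12)C(C(=O)OCC)(C(=O)OCC)O3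
F4 | step 11 | diethyl 2α-(tert-butyldimethylsilyloxy)-5β,11-epoxy-4α,8β-dihydroxyguai-9-ene-12,13-dioate | CC(C)(C)[Si](C)(C)O[C@H]1C[C@@](C)(O)[C@@]23C[C@@H]([C@H](O)C=C(C)[C@H]12)C(C(=O)OCC)(C(=O)OCC)O3
F5 | step 12 | diethyl 2α-(tert-butyldimethylsilyloxy)-5β,11-epoxy-4α,8α-dihydroxyguaiane-12,13-dioate | CC(C)(C)[Si](C)(C)O[C@H]1C[C@@](C)(O)[C@@]23C[C@@H]([C@@H](O)C[C@@H](C)[C@H]12)C(C(=O)OCC)(C(=O)OCC)O3
F6 | step 12 | 2α-(tert-butyldimethylsilyloxy)-5β,11-epoxy-4α,8α-dihydroxyguaiane-12,13-dioic acid | CC(C)(C)[Si](C)(C)O[C@H]1C[C@@](C)(O)[C@@]23C[C@@H]([C@@H](O)C[C@@H](C)[C@H]12)C(C(=O)O)(C(=O)O)O3
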